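**Retrosynthetic overview**

1. Numbering used below: C1 quaternary carbon (Me), C2 CH–O, C3 CH2, C4 C(OH)iPr, C5 ring-fusion CH, C6 CH–O, C7 CH2, C8(Me)=C9, C10 CH2.
2. Target ⇒ triol (last step: double angeloylation of the C2 and C6 hydroxyls) ⇒ bis-silyl ether.
3. Seven-membered ring, formed last: ring-closing metathesis at C8=C9 between an allyl group on C1 and a 2-methylallyl group on C6 of a fully substituted cyclopentane.
4. C4 carbinol ⇒ isopropyl-metal addition to a cyclopentanone; key C5–C6 bond ⇒ intermolecular anti-selective boron aldol of a regio-defined cyclopentanone enolate with 3-methylbut-3-enal (sets C5 and C6).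
5. Enolate and quaternary C1 ⇒ Me2CuLi addition to (S)-3-allyl-4-silyloxycyclopent-2-enone ⇒ (S)-4-silyloxycyclopent-2-enone; the five-membered ring is present from the start.

Assumption: (S)-4-(tert-butyldimethylsilyloxy)cyclopent-2-en-1-one (1) is bought as the single enantiomer (catalogue prostaglandin building block).

**Route**

Step 1
Reactants: 1 (S)-4-(tert-butyldimethylsilyloxy)cyclopent-2-en-1-one; 2 allylmagnesium bromide
Product: 3 (3S,4S)-3-allyl-4-(tert-butyldimethylsilyloxy)-1-(trimethylsilyloxy)cyclopent-1-ene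
Conditions: 2 (2.2 equiv), CuBr·SMe2 (1.1 equiv), THF, −78 °C; then TMSCl, 1, −78 °C; Et3N, pentane work-up, used crude
Reagents that add atoms: chlorotrimethylsilane, C[Si](C)(C)Cl
Why: TMSCl-accelerated conjugate (1,4-) addition of (allyl)2CuMgBr to the enone occurs anti to the silyloxy group and the enolate is trapped regiospecifically as its silyl enol ether, the new C–H stereocenter being of no consequence because it is erased in step 2.

Step 2
Reactants: 3 (3S,4S)-3-allyl-4-(tert-butyldimethylsilyloxy)-1-(trimethylsilyloxy)cyclopent-1-ene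
Product: 4 (S)-3-allyl-4-(tert-butyldimethylsilyloxy)cyclopent-2-en-1-one
Conditions: IBX, 4-methoxypyridine N-oxide, DMSO, rt
Reagents that add atoms: none
Why: IBX dehydrogenation of a silyl enol ether (a Saegusa–Ito-type oxidation run without a transition metal, so the skipped allyl group is not isomerised) reinstalls the enone with the allyl group now on the β-carbon and leaves the silyloxy-bearing stereocenter untouched.

Step 3
Reactants: 4 (S)-3-allyl-4-(tert-butyldimethylsilyloxy)cyclopent-2-en-1-one; 5 methyllithium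
Product: 6 (3R,4S)-3-allyl-4-(tert-butyldimethylsilyloxy)-3-methyl-1-(trimethylsilyloxy)cyclopent-1-ene
Conditions: 5 (2.2 equiv), CuI (1.1 equiv), Et2O, 0 °C; then TMSCl, 4, THF, −78 to −40 °C; Et3N, pentane work-up
Reagents that add atoms: chlorotrimethylsilane, C[Si](C)(C)Cl
Why: Conjugate addition of Me2CuLi to the β,β-disubstituted enone, accelerated by TMSCl, delivers the methyl group anti to the adjacent OTBS group and so sets the quaternary carbon (3R, allyl cis to OTBS), while O-silylation fixes the enolate regiochemistry toward the carbon next to the quaternary centre.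

Step 4
Reactants: 7 3-methylbut-3-en-1-ol
Product: 8 3-methylbut-3-enal
Conditions: Dess–Martin periodinane, NaHCO3, CH2Cl2, 0 °C; cold filtered solution used at once
Reagents that add atoms: none
Why: Dess–Martin oxidation under bicarbonate buffering gives the β,γ-unsaturated aldehyde without acid- or base-induced migration of the double bond into conjugation.

Step 5
Reactants: 6 (3R,4S)-3-allyl-4-(tert-butyldimethylsilyloxy)-3-methyl-1-(trimethylsilyloxy)cyclopent-1-ene; 8 3-methylbut-3-enal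
Product: 12 (2S,3R,4S)-3-allyl-4-(tert-butyldimethylsilyloxy)-2-[(1S)-1-hydroxy-3-methylbut-3-en-1-yl]-3-methylcyclopentan-1-one, via lithium enolate 9 (not isolated), via dicyclohexylboron enolate 10 (not isolated), via boron aldolate 11 (not isolated)
Conditions: MeLi, THF, 0 °C; (c-C6H11)2BCl, −78 °C; 8, −78 to −20 °C; H2O2, pH 7 buffer, MeOH, 0 °C
Reagents that add atoms: none
Why: Intermolecular boron-mediated aldol addition in which MeLi unmasks the regio-defined lithium enolate, exchange to the dicyclohexylboron enolate (necessarily E because the enolate double bond lies in the ring) enforces a chair Zimmerman–Traxler transition state that gives the anti aldol, and the aldehyde adds to the enolate face bearing the small methyl group, opposite the pseudoaxial allyl group and the OTBS flank, which sets ring C2 (S) and the carbinol carbon (S).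

Step 6
Reactants: 12 (2S,3R,4S)-3-allyl-4-(tert-butyldimethylsilyloxy)-2-[(1S)-1-hydroxy-3-methylbut-3-en-1-yl]-3-methylcyclopentan-1-one
Product: 13 (2S,3R,4S)-3-allyl-4-(tert-butyldimethylsilyloxy)-3-methyl-2-[(1S)-3-methyl-1-(triethylsilyloxy)but-3-en-1-yl]cyclopentan-1-one
Conditions: TESOTf, 2,6-lutidine, CH2Cl2, −78 °C
Reagents that add atoms: triethylsilyl trifluoromethanesulfonate, CC[Si](CC)(CC)OS(=O)(=O)C(F)(F)F
Why: Silyl ether formation with the triflate and a hindered base at −78 °C caps the aldol hydroxyl before any retro-aldol or β-elimination can occur and without touching the α-stereocenter.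

Step 7
Reactants: 13 (2S,3R,4S)-3-allyl-4-(tert-butyldimethylsilyloxy)-3-methyl-2-[(1S)-3-methyl-1-(triethylsilyloxy)but-3-en-1-yl]cyclopentan-1-one; 14 isopropylmagnesium chloride
Product: 15 (1R,2S,3R,4S)-3-allyl-4-(tert-butyldimethylsilyloxy)-3-methyl-2-[(1S)-3-methyl-1-(triethylsilyloxy)but-3-en-1-yl]-1-(propan-2-yl)cyclopentan-1-ol
Conditions: 14 (as iPrMgCl·LiCl), LaCl3·2LiCl, THF, 0 °C; H2O
Reagents that add atoms: none
Why: LaCl3·2LiCl-promoted Grignard 1,2-addition suppresses enolisation and β-hydride reduction, and the isopropyl nucleophile attacks the cyclopentanone face opposite the bulky adjacent side chain, so the new tertiary hydroxyl ends up cis to that chain (1R).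

Step 8
Reactants: 15 (1R,2S,3R,4S)-3-allyl-4-(tert-butyldimethylsilyloxy)-3-methyl-2-[(1S)-3-methyl-1-(triethylsilyloxy)but-3-en-1-yl]-1-(propan-2-yl)cyclopentan-1-ol
Product: 16 (1S,3R,3aS,4S,8aR)-1-(tert-butyldimethylsilyloxy)-6,8a-dimethyl-3-(propan-2-yl)-4-(triethylsilyloxy)-1,2,3,3a,4,5,8,8a-octahydroazulen-3-ol
Conditions: second-generation Grubbs catalyst (5 mol %), toluene (2 mM), 80 °C
Reagents that add atoms: none
Why: Ring-closing olefin metathesis between the allyl and 2-methylallyl groups, which sit trans on adjacent ring carbons, closes the seven-membered ring as a trans-fused hydroazulene with a trisubstituted alkene and loss of ethylene, no stereocenter being touched.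

Step 9
Reactants: 16 (1S,3R,3aS,4S,8aR)-1-(tert-butyldimethylsilyloxy)-6,8a-dimethyl-3-(propan-2-yl)-4-(triethylsilyloxy)-1,2,3,3a,4,5,8,8a-octahydroazulen-3-ol
Product: 17 (1S,3R,3aS,4S,8aR)-6,8a-dimethyl-3-(propan-2-yl)-1,2,3,3a,4,5,8,8a-octahydroazulene-1,3,4-triol
Conditions: TBAF, THF, 50 °C
Reagents that add atoms: none
Why: Fluoride-mediated desilylation cleaves both silyl ethers under non-acidic conditions that leave the tertiary alcohol and the trisubstituted alkene intact.

Step 10
Reactants: 17 (1S,3R,3aS,4S,8aR)-6,8a-dimethyl-3-(propan-2-yl)-1,2,3,3a,4,5,8,8a-octahydroazulene-1,3,4-triol; 18 (Z)-2-methylbut-2-enoic acid (angelic acid, two molecules per molecule of 17)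
Product: 20 (1S,3R,3aS,4S,8aR)-3-hydroxy-6,8a-dimethyl-3-(propan-2-yl)-1,2,3,3a,4,5,8,8a-octahydroazulene-1,4-diyl bis[(2Z)-2-methylbut-2-enoate], via mixed anhydride 19 (not isolated)
Conditions: 18, 2,4,6-trichlorobenzoyl chloride, Et3N, toluene, rt; then 17, 80 °C
Reagents that add atoms: none
Why: Yamaguchi-type mixed-anhydride esterification run without a nucleophilic catalyst acylates the two secondary hydroxyls with retention of the Z (angelate) geometry, while the tertiary hydroxyl flanked by the isopropyl group is too hindered to react.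

**Compound list**

1 | (S)-4-(tert-butyldimethylsilyloxy)cyclopent-2-en-1-one | O=C1C=C[C@@H](O[Si](C)(C)C(C)(C)C)C1 | starting material
2 | allylmagnesium bromide | C=CC[Mg]Br | starting material
3 | (3S,4S)-3-allyl-4-(tert-butyldimethylsilyloxy)-1-(trimethylsilyloxy)cyclopent-1-ene (allyl trans to OTBS) | C[Si](C)(C)OC1=C[C@H](CC=C)[C@@H](O[Si](C)(C)C(C)(C)C)C1 | intermediate
4 | (S)-3-allyl-4-(tert-butyldimethylsilyloxy)cyclopent-2-en-1-one | O=C1C=C(CC=C)[C@@H](O[Si](C)(C)C(C)(C)C)C1 | intermediate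
5 | methyllithium | [Li]C | starting material
6 | (3R,4S)-3-allyl-4-(tert-butyldimethylsilyloxy)-3-methyl-1-(trimethylsilyloxy)cyclopent-1-ene (methyl trans, allyl cis to OTBS) | C[Si](C)(C)OC1=C[C@@](C)(CC=C)[C@@H](O[Si](C)(C)C(C)(C)C)C1 | intermediate
7 | 3-methylbut-3-en-1-ol | C=C(C)CCO | starting material
8 | 3-methylbut-3-enal | C=C(C)CC=O | intermediate
9 | lithium (3R,4S)-3-allyl-4-(tert-butyldimethylsilyloxy)-3-methylcyclopent-1-en-1-olate | [Li]OC1=C[C@@](C)(CC=C)[C@@H](O[Si](C)(C)C(C)(C)C)C1 | intermediate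
10 | dicyclohexyl{[(3R,4S)-3-allyl-4-(tert-butyldimethylsilyloxy)-3-methylcyclopent-1-en-1-yl]oxy}borane | C1CCCCC1B(C1CCCCC1)OC1=C[C@@](C)(CC=C)[C@@H](O[Si](C)(C)C(C)(C)C)C1 | intermediate
11 | (1S)-1-[(1S,2R,3S)-2-allyl-3-(tert-butyldimethylsilyloxy)-2-methyl-5-oxocyclopentyl]-3-methylbut-3-en-1-yl dicyclohexylborinate | C=C(C)C[C@H](OB(C1CCCCC1)C1CCCCC1)[C@H]1C(=O)C[C@H](O[Si](C)(C)C(C)(C)C)[C@]1(C)CC=C | intermediate
12 | (2S,3R,4S)-3-allyl-4-(tert-butyldimethylsilyloxy)-2-[(1S)-1-hydroxy-3-methylbut-3-en-1-yl]-3-methylcyclopentan-1-one | C=C(C)C[C@H](O)[C@H]1C(=O)C[C@H](O[Si](C)(C)C(C)(C)C)[C@]1(C)CC=C | intermediate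
13 | (2S,3R,4S)-3-allyl-4-(tert-butyldimethylsilyloxy)-3-methyl-2-[(1S)-3-methyl-1-(triethylsilyloxy)but-3-en-1-yl]cyclopentan-1-one | C=C(C)C[C@H](O[Si](CC)(CC)CC)[C@H]1C(=O)C[C@H](O[Si](C)(C)C(C)(C)C)[C@]1(C)CC=C | intermediate
14 | isopropylmagnesium chloride (used as its LiCl complex) | CC(C)[Mg]Cl | starting material
15 | (1R,2S,3R,4S)-3-allyl-4-(tert-butyldimethylsilyloxy)-3-methyl-2-[(1S)-3-methyl-1-(triethylsilyloxy)but-3-en-1-yl]-1-(propan-2-yl)cyclopentan-1-ol | C=C(C)C[C@H](O[Si](CC)(CC)CC)[C@H]1[C@](O)(C(C)C)C[C@H](O[Si](C)(C)C(C)(C)C)[C@]1(C)CC=C | intermediate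
16 | (1S,3R,3aS,4S,8aR)-1-(tert-butyldimethylsilyloxy)-6,8a-dimethyl-3-(propan-2-yl)-4-(triethylsilyloxy)-1,2,3,3a,4,5,8,8a-octahydroazulen-3-ol (trans-fused) | CC[Si](CC)(CC)O[C@H]1CC(C)=CC[C@@]2(C)[C@@H](O[Si](C)(C)C(C)(C)C)C[C@@](O)(C(C)C)[C@H]12 | intermediate
17 | (1S,3R,3aS,4S,8aR)-6,8a-dimethyl-3-(propan-2-yl)-1,2,3,3a,4,5,8,8a-octahydroazulene-1,3,4-triol | O[C@H]1CC(C)=CC[C@@]2(C)[C@@H](O)C[C@@](O)(C(C)C)[C@H]12 | intermediate
18 | (Z)-2-methylbut-2-enoic acid (angelic acid) | C/C=C(/C)C(=O)O | starting material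
19 | (Z)-2-methylbut-2-enoic 2,4,6-trichlorobenzoic anhydride | C/C=C(/C)C(=O)OC(=O)c1c(Cl)cc(Cl)cc1Cl | intermediate
20 | (1S,3R,3aS,4S,8aR)-3-hydroxy-6,8a-dimethyl-3-(propan-2-yl)-1,2,3,3a,4,5,8,8a-octahydroazulene-1,4-diyl bis[(2Z)-2-methylbut-2-enoate] (CNP0303897.1) | C/C=C(/C)C(=O)O[C@H]1CC(C)=CC[C@@]2(C)[C@@H](OC(=O)/C(C)=C\C)C[C@@](O)(C(C)C)[C@H]12 | target

**Step count and weak points**

Total step count: 10. Longest linear sequence: 9 steps (1 to 20 through steps 1, 2, 3, 5, 6, 7, 8, 9 and 10; step 4 is the one-step side branch to aldehyde 8).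

The three steps most likely to fail:

Step 5 (aldol). The β,γ-unsaturated aldehyde is fragile, and both the facial and the anti selectivity rest on a hindered enolate. Fallback: form the C6–C7 bond by reagent-controlled carbonyl methallylation, setting out from 6 and coming back at 15. The lithium enolate 9 (MeLi on 6) is trapped with gaseous formaldehyde at −78 °C to give the hydroxymethyl ketone F1. TESCl/imidazole gives the triethylsilyl ether F2, and iPrMgCl·LiCl/LaCl3·2LiCl gives the tertiary alcohol F3. PPTS/MeOH frees the primary hydroxyl to give the diol F4, and TEMPO/(diacetoxyiodo)benzene gives the hydroxy aldehyde F5. The Ipc2B(2-methylallyl) antipode matched to the (S)-carbinol (expected to be the one made from (−)-Ipc2BOMe and 2-methylallylmagnesium chloride) at −78 °C, followed by NaBO3·4H2O work-up, gives the homoallylic diol F6. TESOTf/2,6-lutidine at −78 °C silylates only the secondary hydroxyl and returns to 15.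

Step 7 (isopropyl addition). A secondary Grignard reagent on a hindered, enolisable β-silyloxy ketone can reduce or enolise instead of adding. Fallback: bring in the three carbons as an alkenyl group and saturate it after ring closure, setting out from 13 and coming back at 16. Isopropenylmagnesium bromide/CeCl3 in THF at −78 °C (a smaller sp2 nucleophile that cannot transfer a β-hydride) gives the isopropenyl carbinol F7. The second-generation Grubbs catalyst closes the seven-membered ring to the bicyclic diene F8; the 1,1-disubstituted alkene next to the fully substituted carbinol carbon stays a spectator. H2 with RhCl(PPh3)3 saturates only the isopropenyl group and returns to 16.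

Step 10 (double angeloylation). Two hindered secondary hydroxyls must be acylated with an acid that isomerises easily to the tiglate. Fallback: build the Z-alkenes on the ester instead of acylating with the preformed acid, setting out from 17 and arriving at 20. DCC/DMAP esterification with 2-[bis(2,2,2-trifluoroethoxy)phosphoryl]propanoic acid gives the bis(phosphonopropanoate) F9. KN(SiMe3)2/18-crown-6 in THF at −78 °C followed by acetaldehyde (Still–Gennari olefination, Z-selective) forms both angelate double bonds and gives 20.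

**Further compounds**

F1 | step 5 | (2S,3R,4S)-3-allyl-4-(tert-butyldimethylsilyloxy)-2-(hydroxymethyl)-3-methylcyclopentan-1-one | OC[C@H]1C(=O)C[C@H](O[Si](C)(C)C(C)(C)C)[C@]1(C)CC=C
F2 | step 5 | (2S,3R,4S)-3-allyl-4-(tert-butyldimethylsilyloxy)-3-methyl-2-[(triethylsilyloxy)methyl]cyclopentan-1-one | CC[Si](CC)(CC)OC[C@H]1C(=O)C[C@H](O[Si](C)(C)C(C)(C)C)[C@]1(C)CC=C
F3 | step 5 | (1R,2S,3R,4S)-3-allyl-4-(tert-butyldimethylsilyloxy)-3-methyl-1-(propan-2-yl)-2-[(triethylsilyloxy)methyl]cyclopentan-1-ol | CC[Si](CC)(CC)OC[C@H]1[C@](O)(C(C)C)C[C@H](O[Si](C)(C)C(C)(C)C)[C@]1(C)CC=C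
F4 | step 5 | (1R,2S,3R,4S)-3-allyl-4-(tert-butyldimethylsilyloxy)-2-(hydroxymethyl)-3-methyl-1-(propan-2-yl)cyclopentan-1-ol | OC[C@H]1[C@](O)(C(C)C)C[C@H](O[Si](C)(C)C(C)(C)C)[C@]1(C)CC=C
F5 | step 5 | (1R,2R,3S,5R)-2-allyl-3-(tert-butyldimethylsilyloxy)-5-hydroxy-2-methyl-5-(propan-2-yl)cyclopentane-1-carbaldehyde | O=C[C@H]1[C@](O)(C(C)C)C[C@H](O[Si](C)(C)C(C)(C)C)[C@]1(C)CC=C
F6 | step 5 | (1R,2S,3R,4S)-3-allyl-4-(tert-butyldimethylsilyloxy)-2-[(1S)-1-hydroxy-3-methylbut-3-en-1-yl]-3-methyl-1-(propan-2-yl)cyclopentan-1-ol | C=C(C)C[C@H](O)[C@H]1[C@](O)(C(C)C)C[C@H](O[Si](C)(C)C(C)(C)C)[C@]1(C)CC=C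
F7 | step 7 | (1S,2S,3R,4S)-3-allyl-4-(tert-butyldimethylsilyloxy)-3-methyl-2-[(1S)-3-methyl-1-(triethylsilyloxy)but-3-en-1-yl]-1-(prop-1-en-2-yl)cyclopentan-1-ol | C=C(C)C[C@H](O[Si](CC)(CC)CC)[C@H]1[C@](O)(C(C)=C)C[C@H](O[Si](C)(C)C(C)(C)C)[C@]1(C)CC=C
F8 | step 7 | (1S,3S,3aS,4S,8aR)-1-(tert-butyldimethylsilyloxy)-6,8a-dimethyl-3-(prop-1-en-2-yl)-4-(triethylsilyloxy)-1,2,3,3a,4,5,8,8a-octahydroazulen-3-ol | CC[Si](CC)(CC)O[C@H]1CC(C)=CC[C@@]2(C)[C@@H](O[Si](C)(C)C(C)(C)C)C[C@@](O)(C(C)=C)[C@H]12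
F9 | step 10 | (1S,3R,3aS,4S,8aR)-3-hydroxy-6,8a-dimethyl-3-(propan-2-yl)-1,2,3,3a,4,5,8,8a-octahydroazulene-1,4-diyl bis{2-[bis(2,2,2-trifluoroethoxy)phosphoryl]propanoate} (mixture at the two phosphonate α-carbons) | CC(P(=O)(OCC(F)(F)F)OCC(F)(F)F)C(=O)O[C@H]1CC(C)=CC[C@@]2(C)[C@@H](OC(=O)C(C)P(=O)(OCC(F)(F)F)OCC(F)(F)F)C[C@@](O)(C(C)C)[C@H]12
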